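The numbers in the tables stem from a simulated flask with made-up constants; scatter was added.

The slowness that sets in early is the thing to read in the gamma run, at 25 °C with 1.7 mol% of free catalyst. Side product gains 17.6% in the first 3.00 min but 9 percentage points in the next 3.00 min. That is about half the pace, while 73.4% of the starting material remains, so the pace falls further than starting material does.

all flasks: starting material 0.50 M
- epsilon: second substrate 1 equiv; reagent 1 equiv; free catalyst 2.5 mol%; temperature 10 °C; run made earlier
- gamma: second substrate 1 equiv; reagent 1 equiv; free catalyst 1.7 mol%; temperature 25 °C; run made earlier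
- beta: second substrate 1 equiv; reagent 1 equiv; free catalyst 3.8 mol%; temperature 10 °C; run made earlier
- autumn: second substrate 1.00 equiv; reagent 1.00 equiv; free catalyst 2.5 mol%; everything together at the start at 5 °C, warmed to 25 °C at 1.5 min; time 8.0 min
- dawn: second substrate 1.00 equiv (in portions, 4, over 1.5 min); reagent 1.00 equiv; free catalyst 2.5 mol%; temperature 25 °C; first portion at the start, last at 1.5 min; time 8.0 min
- winter: second substrate 1.00 equiv; reagent 1.00 equiv (fed, over 1.5 min); free catalyst 2.5 mol%; temperature 25 °C; all else is in the flask from the start; the feed brings no volume worth counting; time 8.0 min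
- spring: second substrate 1.00 equiv; reagent 1.00 equiv; free catalyst 2.5 mol%; temperature 25 °C; everything together at the start; time 8.0 min
- midnight: second substrate 1.00 equiv (fed, over 1.5 min); reagent 1.00 equiv; free catalyst 2.5 mol%; the addition at 5 °C, then warmed to 25 °C; the feed brings no volume worth counting; time 8.0 min

- epsilon (time / min: side product / %, target / %): 4.00: 6.8, 1.8; 8.00: 12.0, 0.6; 12.0: 18.0, 0.7; 15.0: 21.0, 0.6
- gamma (time / min: side product / %, target / %): 0.500: 3.5, 0.7; 1.33: 8.1, 0.3; 3.00: 17.6, 0.2; 6.00: 26.6, 0
- beta (time / min: side product / %, target / %): 1.00: 1.7, 1.4; 3.00: 5.5, 1.5; 6.00: 11.2, 1.5; 12.0: 20.0, 1.7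

(each reading ± 0.5 percentage points)

- percent here means starting material units held: one side product counts as two
- a reading or a percentage of target counts all its forms, free or not

- the flask that comes out highest in amount of side product, in percent of the starting material charged; "all alike" if 1.5 percentage points covers them all (autumn / dawn / winter / spring / midnight / all alike)
- amount of side product at the end, in percent of the starting material charged, autumn
- amount of side product at the end, in percent of the starting material charged, dawn
- amount of side product at the end, in percent of the starting material charged, winter
- amount of side product at the end, in percent of the starting material charged, spring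
- amount of side product at the end, in percent of the starting material charged, midnight

**Both ends.** A curve that bends this early can be solved at its two ends, a starting pace and a final level, joined by a steady closing of the gap. The two gamma readings of side product, one at twice the time of the other and each carrying a scatter of 0.5 points, give 36.0% for the ceiling, the level at which the joined curve for gamma stops gaining. They also give a closing rate of 0.224 min⁻¹.

**Spring beside gamma.** Spring has the same charges and temperature as gamma but more catalyst, 2.5 mol% against 1.7 mol%. This reckoning keeps the ceiling and scales the closing rate with loading, to 0.329 min⁻¹, so spring closes faster than gamma towards the same level. That gives 33.4% for spring at 8.0 min. Winter's steady feed counts as a late start of 0.750 min, which gives 32.7%. The two differ by 0.70 points, less than the margin.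

**The forecast.** The forecast names spring as highest, at 40% (34% to 46%), with dawn at 38.5%, winter at 37.5%, autumn at 36.5% and midnight at 36%. Its spring rests on “Integrating with depletion of all three components”, and it stands above the reckoning here.

**The result.** Dawn comes out highest at 39.7%, 4.7 points above spring at 35.0%, with midnight at 33.9%, autumn at 32.9% and winter at 32.1%.

    starting material + free catalyst ⇌ catalyst intermediate A (K = 1.30 L mol⁻¹, k = 2.20 L mol⁻¹ s⁻¹, Ea = 48.0 kJ mol⁻¹, ΔH = 11.0 kJ mol⁻¹)
    reagent + catalyst intermediate A → free catalyst + target (k = 0.450 L mol⁻¹ s⁻¹, Ea = 64.0 kJ mol⁻¹)
    second substrate + free catalyst ⇌ catalyst intermediate B (K = 80.0 L mol⁻¹, k = 0.780 L mol⁻¹ s⁻¹, Ea = 60.0 kJ mol⁻¹, ΔH = −44.0 kJ mol⁻¹)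
    reagent + catalyst intermediate B → free catalyst + second product (k = 0.550 L mol⁻¹ s⁻¹, Ea = 39.0 kJ mol⁻¹)
    starting material + target → side product (k = 0.260 L mol⁻¹ s⁻¹, Ea = 62.0 kJ mol⁻¹)
    free catalyst + target ⇌ idle complex, settled at all times (K = 110 L mol⁻¹, ΔH = −75.0 kJ mol⁻¹)
    (constants at 25 °C)

**Reagent's path.** In winter, reagent is used 3.7 times as fast on catalyst intermediate B as on catalyst intermediate A at 2.98 min, and 6.3 times as fast at 8.00 min. The step to second product therefore takes the larger share. Winter stands at 89.2% of the ceiling with 15.4% of its reagent left, and at ten times the time it gives 35.7%. Dawn, at that time, gives 42.2%, more than winter, with reagent at 0% and 57.7% of starting material remaining: in dawn, reagent is the limiting reagent.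

**Earlier reading.** For winter read at 5.0 min, the ceiling curve gives 27.1%. The flask holds 25.4%, with 34.7% of its reagent left.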